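All constants are made up; the result is computed.

The pitfall is to divide the whole charge of E by the chains, as if ash and oak ran through their E. I follow the fraction of E left instead.

common to all: E 0.50 M (fed, over 40 min); L 10.0 mM; time 3.0 h
- ash: G 0.2 mol%
- oak: G 0.4 mol%

    G → 2 Q (k1 = 1.5 × 10⁻⁴ s⁻¹)
    E + Q → X + J (k2 = 2.8 × 10⁵ M⁻¹ s⁻¹)
    E + X → J + X, rate k3*[X]*[E] (k3 = 9100 M⁻¹ s⁻¹)
    2 X → X2 (k4 = 5 × 10⁸ M⁻¹ s⁻¹)
    L + E → L.E (k5 = 0.024 M⁻¹ s⁻¹)

1. which of the two ends with the longer chains by the average number of monomer units in a chain (living and dead chains, two that joined counted as one) ("neither" if they lie within 10%) (ash / oak / neither)
2. average number of monomer units in a chain (living and dead chains, two that joined counted as one) at the end, ash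
3. average number of monomer units in a chain (living and dead chains, two that joined counted as one) at the end, oak

- for a step with 2 of a species take k times the square, and two of it per event
- the average divides the monomer in chains by the number of chains, living and dead together; two radicals that join make one chain
- run time (ash): 3.0 h

- I count chains first. One G gives 2 Q, each Q starts one X, and two X join into one chain, so one G spent is one chain. The fraction of G left at the end is 19.8%, the same in ash and oak.
- The half-life of L in ash is 0.96 min if the whole charge of E stands there at once, but E is fed. With E rising steadily during the feed, I reckon that half of L in ash reacts in about 8.78 min, within the feed of 40 min. I book 2.00% of the E charge as L.E.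
- I take X at its quasi-steady state, where the radicals made from G balance the radicals lost in pairs. The logarithm of the fraction of E left then falls with a slope equal to the concentration of X times the rate constant of chain growth.
- In ash that slope would be 0.567 h⁻¹ with G whole. It fades with the square root of the fraction of G left, on a time scale of 3.70 h.
- The feed delivers E on average at 20.0 min, so my line starts there, at a slope of 0.519 h⁻¹.
- The depth, the logarithm of the fraction of fed E that escapes the chains, reaches 0.986 at the end of ash. Its level, once G has decomposed, is 1.92.
- Oak has twice the G of ash, so it has twice the chains, but its depth is 1.39.
- Dividing the fraction in J by the fraction in chains, I get 383 for ash and 230 for oak. The longer chains are in ash.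
- The forecast names ash, with 383 (350 to 415) for ash and 229 (208 to 250) for oak. Its ground: “doubling G doubles the chains”.
- The simulation gives 383 for ash and 230 for oak, so the longer chains are in ash.
- In ash, G has a half-life of 1.3 h against a run of 3.0 h, and 19.8% of it remains at the end. The depth leaves 36.6% of the charge as E, and the flask holds 36.5%.
- The neighbour is ash with 0.12 mol% of G. Its depth is 0.764, which leaves 45.6% as E and gives chains of 544 units. That flask holds 46% of its E and reads 544.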